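**Plan**

- The target is a 2-O-alkyl glycerol whose eight-carbon chain sits on C10 of a cis,anti,cis,anti,cis-fused tetracyclo[6.4.0.0(2,7).0(3,6)]dodecane: ring A = cyclohexane C1/C8–C12, ring B = cyclobutane C1–C2–C7–C8, ring C = cyclobutane C2–C3–C6–C7, ring D = cyclobutane C3–C4–C5–C6.
- Retrosynthetic cuts, in order: the benzylidene acetal on the glycerol; the C9–H/C10–H bonds (alkene); the C10–C1' bond (aldol condensation at a C9 ketone); both bonds from ring A into ring B (C1–C2 and C8–C7); the C2=C7 alkene of bicyclo[2.2.0]hex-2-ene (sulfone extrusion).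
- Enabling feature: ring B shares the C1–C8 edge with ring A and C8 is flanked by C9, so a C9 carbonyl makes C1=C8 the enone of cyclohex-2-enone; its triplet adds to the strained, symmetric C2=C7 alkene and the diradical closes ring B through the C8–C7 bond.
- Forward: rings C and D first (bicyclohexene from a cyclobutane anhydride); ring B closed onto commercial ring A in one photochemical step; then the glycerol-bearing C8 aldehyde is joined at C10 and the C9 oxygen is removed with transposition of the alkene to C9=C10.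
- Stereochemistry: C3/C6 from the meso anhydride; in the key step C1 (absolute) from a chiral Lewis acid, C2/C7 from exo attack on the bicyclohexene, C8 from cis closure with convergent epimerisation; C10 last, by hydrogenation on the convex face of ring A.

Key step: step 6

Remark: which antipode of the oxazaborolidine delivers the (1S,8S) series is assigned by analogy with simple alkenes and is to be fixed in a first run; both antipodes are available from D- and L-proline.

**Route**

Step 1
Reactants: 1 cis-cyclobutane-1,2-dicarboxylic anhydride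
Product: 2 cis-cyclobutane-1,2-diyldimethanol
Conditions: LiAlH4, THF, 0 °C to reflux; aqueous NaOH work-up
Reagents that add atoms: none
Why: Hydride reduction of a cyclic anhydride to the 1,4-diol; the cis relationship of the carbons that become C3 and C6 is inherited from 1.

Step 2
Reactants: 2 cis-cyclobutane-1,2-diyldimethanol
Product: 3 cis-cyclobutane-1,2-diylbis(methylene) dimethanesulfonate
Conditions: MsCl, Et3N, CH2Cl2, 0 °C
Reagents that add atoms: methanesulfonyl chloride, CS(=O)(=O)Cl
Why: Sulfonylation of both primary alcohols sets up a double SN2 displacement; no stereocentre is touched.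

Step 3
Reactants: 3 cis-cyclobutane-1,2-diylbis(methylene) dimethanesulfonate
Product: 4 cis-3-thiabicyclo[3.2.0]heptane
Conditions: Na2S·9H2O, EtOH/H2O, reflux
Reagents that add atoms: sodium sulfide, [Na+].[Na+].[S-2]
Why: Double SN2 displacement by sulfide closes the thiolane (5-exo-tet) on the cis-disposed arms.

Step 4
Reactants: 4 cis-3-thiabicyclo[3.2.0]heptane
Product: 6 2-chloro-3-thiabicyclo[3.2.0]heptane 3,3-dioxide, via α-chloro sulfide 5 (not isolated)
Conditions: NCS, CH2Cl2, 0 °C to rt; then mCPBA (2.2 equiv), 0 °C to rt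
Reagents that add atoms: N-chlorosuccinimide, O=C1CCC(=O)N1Cl; 3-chloroperoxybenzoic acid, OOC(=O)c1cccc(Cl)c1
Why: α-Chlorination of the sulfide through the chlorosulfonium ion (Pummerer-type) followed by peracid oxidation to the sulfone; the C–Cl centre forms as a mixture, which is harmless because both epimers react in step 5.

Step 5
Reactants: 6 2-chloro-3-thiabicyclo[3.2.0]heptane 3,3-dioxide
Product: 7 bicyclo[2.2.0]hex-2-ene
Conditions: KOtBu (3 equiv), DMSO, 20 °C; vacuum transfer into a −78 °C trap, kept as a CH2Cl2 solution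
Reagents that add atoms: none
Why: Ramberg–Bäcklund reaction: α'-deprotonation, 1,3-displacement of chloride to the episulfone and cheletropic loss of SO2 give the cyclobutene with the cis ring fusion retained.

Step 6
Reactants: 7 bicyclo[2.2.0]hex-2-ene; 8 cyclohex-2-en-1-one
Product: 10 (1S,2S,3S,6R,7S,8S)-tetracyclo[6.4.0.0(2,7).0(3,6)]dodecan-9-one, via trans-fused C8 epimer 9 (not isolated)
Conditions: 7 (3 equiv), AlBr3-activated B-(2,4,6-trifluorophenyl)oxazaborolidine of α,α-bis(3,5-dimethylphenyl)prolinol (50 mol %), CH2Cl2, −75 °C, hν 366 nm; then basic Al2O3, CH2Cl2, rt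
Reagents that add atoms: none
Why: Binding of the AlBr3-activated oxazaborolidine to the carbonyl of 8 shifts its absorption so that only the chiral complex is excited at 366 nm; its triplet attacks the alkene of 7 at the β-carbon (future C1–C2 bond), and the triplet 1,4-diradical (α-keto radical at future C8, cyclobutyl radical at future C7) closes ring B after spin inversion by forming the C8–C7 bond, a four-membered ring closure by radical recombination (formal [2+2]). The closest known reaction type is the chiral-Lewis-acid-catalysed enantioselective intermolecular [2+2] photocycloaddition of cyclohex-2-enone with unactivated alkenes, together with uncatalysed enone–cyclobutene photocycloadditions. C1 is set by the catalyst, which shields one face of the enone β-carbon; C2 and C7 are set by attack on the convex (exo) face of 7, which places rings B and D anti across ring C; C8 is set by cis closure, and any trans-fused adduct 9 is epimerised through its enol on basic alumina to the more stable cis ketone, so both closures converge on 10. Rings A and C lie anti across ring B because the diradical closes with the two ring residues on opposite faces of the new cyclobutane, the usual cis-anti-cis outcome for cyclic partners. No regiochemical question arises because the two alkene carbons of 7 are equivalent, and 7 cannot dimerise because it does not absorb at 366 nm; the enantioface selectivity that is needed rests on the high catalyst loading outrunning the weak background excitation of free 8.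

Step 7
Reactants: 11 cis-2-phenyl-1,3-dioxan-5-ol; 12 9-bromonon-1-ene
Product: 13 cis-5-(non-8-en-1-yloxy)-2-phenyl-1,3-dioxane
Conditions: NaH, DMF, 0 °C to rt, cat. Bu4NI
Reagents that add atoms: none
Why: Williamson ether synthesis of the secondary alkoxide with a primary bromide; the acetal stereocentres are not involved.

Step 8
Reactants: 13 cis-5-(non-8-en-1-yloxy)-2-phenyl-1,3-dioxane
Product: 14 8-[(cis-2-phenyl-1,3-dioxan-5-yl)oxy]octanal
Conditions: OsO4 (2 mol %), NaIO4, 2,6-lutidine, dioxane/H2O 3:1, rt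
Reagents that add atoms: sodium periodate, [Na+].[O-]I(=O)(=O)=O (terminal oxygen source, transferred through osmium tetroxide, O=[Os](=O)(=O)=O)
Why: Lemieux–Johnson cleavage (dihydroxylation, then periodate cleavage) of the terminal alkene; 2,6-lutidine keeps the medium neutral so the benzylidene acetal survives.

Step 9
Reactants: 10 (1S,2S,3S,6R,7S,8S)-tetracyclo[6.4.0.0(2,7).0(3,6)]dodecan-9-one; 14 8-[(cis-2-phenyl-1,3-dioxan-5-yl)oxy]octanal
Product: 15 (1S,2S,3S,6R,7S,8S)-10-{1-hydroxy-8-[(cis-2-phenyl-1,3-dioxan-5-yl)oxy]octyl}tetracyclo[6.4.0.0(2,7).0(3,6)]dodecan-9-one (epimers at C10 and C1')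
Conditions: LDA, THF, −78 °C; then 14, −78 °C; AcOH quench
Reagents that add atoms: none
Why: Kinetic lithium enolate formation at the C10 methylene (the C8 methine is tertiary and its enolate would be an alkylidenecyclobutane) and aldol addition to the aldehyde; the two new stereocentres form as a mixture and are both erased in steps 10 and 12.

Step 10
Reactants: 15 aldol adduct (as above)
Product: 17 (1S,2S,3S,6R,7S,8S,10E)-10-{8-[(cis-2-phenyl-1,3-dioxan-5-yl)oxy]octylidene}tetracyclo[6.4.0.0(2,7).0(3,6)]dodecan-9-one, via β-mesyloxy ketone 16 (not isolated)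
Conditions: MsCl, Et3N, CH2Cl2, 0 °C; then DBU, rt
Reagents that add atoms: none
Why: Mesylation and E1cB elimination give the conjugated exocyclic enone, expected as the E isomer on thermodynamic grounds; the alkene geometry has no bearing on step 12.

Step 11
Reactants: 17 exocyclic enone (as above)
Product: 18 4-methylbenzenesulfonohydrazone of 17 at C9
Conditions: TsNHNH2, EtOH, 50 °C
Reagents that add atoms: 4-methylbenzenesulfonohydrazide, NNS(=O)(=O)c1ccc(C)cc1
Why: Condensation of the ketone with the sulfonyl hydrazide; neutral conditions spare the acetal and the C8 stereocentre.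

Step 12
Reactants: 18 tosylhydrazone (as above)
Product: 21 cis-2-phenyl-5-({8-[(1S,2S,3S,6R,7S,8S)-tetracyclo[6.4.0.0(2,7).0(3,6)]dodec-9-en-10-yl]octyl}oxy)-1,3-dioxane, via N-boryl tosylhydrazide 19 (not isolated), via allylic diazene 20 (not isolated)
Conditions: catecholborane, CHCl3, 0 °C; then NaOAc·3H2O, reflux (61 °C)
Reagents that add atoms: none
Why: Catecholborane reduction of an α,β-unsaturated tosylhydrazone with alkene transposition: 1,2-hydroboration of C=N, acetate-induced loss of sulfinate to the allylic diazene and retro-ene loss of N2 move the alkene into ring A (C9=C10) and deliver hydrogen to C1'; no stereocentre is formed and any E/Z or endocyclic enone isomer carried from step 10 would converge on 21.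

Step 13
Reactants: 21 ring A alkene (as above)
Product: 22 cis-2-phenyl-5-({8-[(1R,2S,3S,6R,7R,8S,10S)-tetracyclo[6.4.0.0(2,7).0(3,6)]dodecan-10-yl]octyl}oxy)-1,3-dioxane
Conditions: H2 (1 atm), [Ir(cod)(PCy3)(py)]PF6 (5 mol %), CH2Cl2, rt
Reagents that add atoms: none
Why: Homogeneous hydrogenation of the trisubstituted alkene; hydrogen is delivered to the convex face of ring A (the face of the C1–H and C8–H bonds, away from ring B), which places the chain at C10 cis to ring B (10S), and a soluble catalyst avoids hydrogenolysis of the strained cyclobutanes.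

Step 14
Reactants: 22 saturated acetal (as above)
Product: 23 2-({8-[(1R,2S,3S,6R,7R,8S,10S)-tetracyclo[6.4.0.0(2,7).0(3,6)]dodecan-10-yl]octyl}oxy)propane-1,3-diol
Conditions: AcOH/H2O 4:1, THF, 50 °C
Reagents that add atoms: none
Why: Acid-catalysed hydrolysis of the benzylidene acetal frees the 1,3-diol; the saturated ladderane has no acid-labile group and the temperature stays well below its thermal limit.

**Compound list**

1 | cis-cyclobutane-1,2-dicarboxylic anhydride (meso) | O=C1OC(=O)[C@@H]2CC[C@H]12 | starting material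
2 | cis-cyclobutane-1,2-diyldimethanol | OC[C@@H]1CC[C@@H]1CO | intermediate
3 | cis-cyclobutane-1,2-diylbis(methylene) dimethanesulfonate | CS(=O)(=O)OC[C@@H]1CC[C@@H]1COS(C)(=O)=O | intermediate
4 | cis-3-thiabicyclo[3.2.0]heptane | S1C[C@@H]2CC[C@@H]2C1 | intermediate
5 | 2-chloro-3-thiabicyclo[3.2.0]heptane (cis-fused, racemic, one enantiomer drawn, C2 epimers) | S1C[C@@H]2CC[C@@H]2C1Cl | intermediate (not isolated)
6 | 2-chloro-3-thiabicyclo[3.2.0]heptane 3,3-dioxide (cis-fused, racemic, one enantiomer drawn, C2 epimers) | O=S1(=O)C[C@@H]2CC[C@@H]2C1Cl | intermediate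
7 | bicyclo[2.2.0]hex-2-ene (cis-fused, meso) | C1=C[C@@H]2CC[C@H]12 | intermediate
8 | cyclohex-2-en-1-one | O=C1C=CCCC1 | starting material
9 | (1S,2S,3S,6R,7S,8R)-tetracyclo[6.4.0.0(2,7).0(3,6)]dodecan-9-one (rings A/B trans-fused; minor photoadduct, epimerised on alumina) | C1CC[C@@H]2[C@@H](C1=O)[C@H]1[C@@H]3CC[C@@H]3[C@@H]21 | intermediate (not isolated)
10 | (1S,2S,3S,6R,7S,8S)-tetracyclo[6.4.0.0(2,7).0(3,6)]dodecan-9-one (cis,anti,cis,anti,cis) | C1CC[C@@H]2[C@H](C1=O)[C@H]1[C@@H]3CC[C@@H]3[C@@H]21 | intermediate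
11 | cis-2-phenyl-1,3-dioxan-5-ol | O[C@H]1CO[C@@H](c2ccccc2)OC1 | starting material
12 | 9-bromonon-1-ene | BrCCCCCCCC=C | starting material
13 | cis-5-(non-8-en-1-yloxy)-2-phenyl-1,3-dioxane | c1ccccc1[C@H]1OC[C@H](CO1)OCCCCCCCC=C | intermediate
14 | 8-[(cis-2-phenyl-1,3-dioxan-5-yl)oxy]octanal | c1ccccc1[C@H]1OC[C@H](CO1)OCCCCCCCC=O | intermediate
15 | (1S,2S,3S,6R,7S,8S)-10-{1-hydroxy-8-[(cis-2-phenyl-1,3-dioxan-5-yl)oxy]octyl}tetracyclo[6.4.0.0(2,7).0(3,6)]dodecan-9-one (epimers at C10 and C1') | c1ccccc1[C@H]1OC[C@H](CO1)OCCCCCCCC(O)C1CC[C@@H]2[C@H](C1=O)[C@H]1[C@@H]3CC[C@@H]3[C@@H]21 | intermediate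
16 | methanesulfonate of 15 at the C1' hydroxyl | c1ccccc1[C@H]1OC[C@H](CO1)OCCCCCCCC(OS(C)(=O)=O)C1CC[C@@H]2[C@H](C1=O)[C@H]1[C@@H]3CC[C@@H]3[C@@H]21 | intermediate (not isolated)
17 | (1S,2S,3S,6R,7S,8S,10E)-10-{8-[(cis-2-phenyl-1,3-dioxan-5-yl)oxy]octylidene}tetracyclo[6.4.0.0(2,7).0(3,6)]dodecan-9-one | c1ccccc1[C@H]1OC[C@H](CO1)OCCCCCCC/C=C1\CC[C@@H]2[C@H](C1=O)[C@H]1[C@@H]3CC[C@@H]3[C@@H]21 | intermediate
18 | 4-methylbenzenesulfonohydrazone of 17 at C9 | c1ccccc1[C@H]1OC[C@H](CO1)OCCCCCCC/C=C1\CC[C@@H]2[C@H](C1=NNS(=O)(=O)c1ccc(C)cc1)[C@H]1[C@@H]3CC[C@@H]3[C@@H]21 | intermediate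
19 | N-(1,3,2-benzodioxaborol-2-yl) N'-tosyl hydrazide at C9 (C9 epimers, exocyclic alkene intact) | c1ccccc1[C@H]1OC[C@H](CO1)OCCCCCCC/C=C1\CC[C@@H]2[C@H](C1N(B1Oc3ccccc3O1)NS(=O)(=O)c1ccc(C)cc1)[C@H]1[C@@H]3CC[C@@H]3[C@@H]21 | intermediate (not isolated)
20 | allylic diazene at C9 (C9 epimers, exocyclic alkene intact) | c1ccccc1[C@H]1OC[C@H](CO1)OCCCCCCC/C=C1\CC[C@@H]2[C@H](C1N=N)[C@H]1[C@@H]3CC[C@@H]3[C@@H]21 | intermediate (not isolated)
21 | cis-2-phenyl-5-({8-[(1S,2S,3S,6R,7S,8S)-tetracyclo[6.4.0.0(2,7).0(3,6)]dodec-9-en-10-yl]octyl}oxy)-1,3-dioxane | c1ccccc1[C@H]1OC[C@H](CO1)OCCCCCCCCC=1CC[C@@H]2[C@H](C=1)[C@H]1[C@@H]3CC[C@@H]3[C@@H]21 | intermediate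
22 | cis-2-phenyl-5-({8-[(1R,2S,3S,6R,7R,8S,10S)-tetracyclo[6.4.0.0(2,7).0(3,6)]dodecan-10-yl]octyl}oxy)-1,3-dioxane | c1ccccc1[C@H]1OC[C@H](CO1)OCCCCCCCC[C@H]1CC[C@@H]2[C@H](C1)[C@H]1[C@@H]3CC[C@@H]3[C@@H]21 | intermediate
23 | 2-({8-[(1R,2S,3S,6R,7R,8S,10S)-tetracyclo[6.4.0.0(2,7).0(3,6)]dodecan-10-yl]octyl}oxy)propane-1,3-diol | OCC(CO)OCCCCCCCC[C@H]1CC[C@@H]2[C@H](C1)[C@H]1[C@@H]3CC[C@@H]3[C@@H]21 | target

**Count and risks**

Total steps: 14. Longest linear sequence: 12 (steps 1–6, then 9–14); steps 7–8 form the side branch.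

Steps most likely to fail:

1. Step 6. The Lewis acid may trigger cationic oligomerisation of the strained alkene, or background excitation of uncomplexed enone may erode the enantiofacial control. Fallback, setting out from 7 and 8 and returning at 10: direct irradiation without Lewis acid (350–366 nm, CH2Cl2, −78 °C, then basic Al2O3) should give 10 together with its mirror image, the ent-ketone F1, as the racemate. NaBH4 (MeOH, 0 °C) should reduce both from the convex face to the (9S)-alcohol F2 and its mirror image, the (9R)-alcohol F3. Lipase-catalysed acylation (Candida antarctica lipase B, vinyl acetate, MTBE, rt) is expected, by the empirical rule for secondary alcohols, to acetylate the (9R)-alcohol to the acetate F4. After chromatographic separation, Dess–Martin periodinane should oxidise F2 to 10.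

2. Step 12. Hydride transfer to the hindered conjugated hydrazone may be sluggish or unselective (conjugate reduction), or the borane may open the acetal. Fallback, setting out from 17 and returning at 21: Luche reduction (NaBH4, CeCl3·7H2O, MeOH, −40 °C) should give the allylic alcohol F5. Mitsunobu displacement with 2-nitrobenzenesulfonohydrazide (PPh3, DEAD, N-methylmorpholine, THF, −30 °C) should give the N-allyl sulfonylhydrazine F6. On warming to rt this should lose sulfinic acid to the same diazene 20, whose retro-ene loss of dinitrogen gives 21.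

3. Step 13. Facial selectivity of hydrogen delivery may be poor, or the alkene may migrate before reduction, leading to the C10 epimer. Fallback, setting out from 17 and returning at 22, with C10 set next to the carbonyl instead: conjugate reduction with [(Ph3P)CuH]6 (wet benzene, rt) and kinetic protonation of the enolate on the convex face should give the (10S)-ketone F7. TsNHNH2 (EtOH, rt) should give the tosylhydrazone F8. Catecholborane, then NaOAc·3H2O (CHCl3, 0 °C to reflux), should pass through the N-boryl hydrazide F9 and the alkyl diazene F10 to 22.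

**Further compounds**

F1 | step 6 | (1R,2R,3R,6S,7R,8R)-tetracyclo[6.4.0.0(2,7).0(3,6)]dodecan-9-one (mirror image of 10) | C1CC[C@H]2[C@@H](C1=O)[C@@H]1[C@H]3CC[C@H]3[C@H]21
F2 | step 6 | (1S,2S,3S,6R,7S,8S,9S)-tetracyclo[6.4.0.0(2,7).0(3,6)]dodecan-9-ol | C1CC[C@@H]2[C@H]([C@H]1O)[C@H]1[C@@H]3CC[C@@H]3[C@@H]21
F3 | step 6 | (1R,2R,3R,6S,7R,8R,9R)-tetracyclo[6.4.0.0(2,7).0(3,6)]dodecan-9-ol | C1CC[C@H]2[C@@H]([C@@H]1O)[C@@H]1[C@H]3CC[C@H]3[C@H]21
F4 | step 6 | (1R,2R,3R,6S,7R,8R,9R)-tetracyclo[6.4.0.0(2,7).0(3,6)]dodecan-9-yl acetate | C1CC[C@H]2[C@@H]([C@@H]1OC(C)=O)[C@@H]1[C@H]3CC[C@H]3[C@H]21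
F5 | step 12 | (1S,2S,3S,6R,7S,8S,9R,10E)-10-{8-[(cis-2-phenyl-1,3-dioxan-5-yl)oxy]octylidene}tetracyclo[6.4.0.0(2,7).0(3,6)]dodecan-9-ol | c1ccccc1[C@H]1OC[C@H](CO1)OCCCCCCC/C=C1\CC[C@@H]2[C@H]([C@H]1O)[C@H]1[C@@H]3CC[C@@H]3[C@@H]21
F6 | step 12 | 1-(2-nitrobenzenesulfonyl)-1-[(9S,10E)-10-alkylidene-tetracyclododecan-9-yl]hydrazine (C9 inverted relative to F5) | c1ccccc1[C@H]1OC[C@H](CO1)OCCCCCCC/C=C1\CC[C@@H]2[C@H]([C@@H]1N(N)S(=O)(=O)c1ccccc1[N+](=O)[O-])[C@H]1[C@@H]3CC[C@@H]3[C@@H]21
F7 | step 13 | (1S,2S,3S,6R,7S,8S,10S)-10-{8-[(cis-2-phenyl-1,3-dioxan-5-yl)oxy]octyl}tetracyclo[6.4.0.0(2,7).0(3,6)]dodecan-9-one | c1ccccc1[C@H]1OC[C@H](CO1)OCCCCCCCC[C@H]1CC[C@@H]2[C@H](C1=O)[C@H]1[C@@H]3CC[C@@H]3[C@@H]21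
F8 | step 13 | 4-methylbenzenesulfonohydrazone of F7 at C9 | c1ccccc1[C@H]1OC[C@H](CO1)OCCCCCCCC[C@H]1CC[C@@H]2[C@H](C1=NNS(=O)(=O)c1ccc(C)cc1)[C@H]1[C@@H]3CC[C@@H]3[C@@H]21
F9 | step 13 | N-(1,3,2-benzodioxaborol-2-yl) N'-tosyl hydrazide from F8 (C9 epimers) | c1ccccc1[C@H]1OC[C@H](CO1)OCCCCCCCC[C@H]1CC[C@@H]2[C@H](C1N(B1Oc3ccccc3O1)NS(=O)(=O)c1ccc(C)cc1)[C@H]1[C@@H]3CC[C@@H]3[C@@H]21
F10 | step 13 | alkyl diazene at C9 from F9 (C9 epimers) | c1ccccc1[C@H]1OC[C@H](CO1)OCCCCCCCC[C@H]1CC[C@@H]2[C@H](C1N=N)[C@H]1[C@@H]3CC[C@@H]3[C@@H]21
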